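**Retrosynthetic overview**
- The target (2R,3R)-dihydroflavonol is traced back to a seven-membered 2-aryl-4H-1,3-benzodioxepin-5-one; the key step is a ring contraction by 1,2-shift of the acetal carbon from O3 to the adjacent CH2 carbon, which forms C2–C3, ring C and both stereocentres at once.
- The seven-membered acetal comes from dehydrative acetalisation of a ring A 2,ω-dihydroxy ketone with 4-hydroxy-3,5-diprenylbenzaldehyde (ring B).
- The ring A ketone comes from resorcinol by two MOM-directed ortho-lithiations (prenyl bromide, then a chloroacetyl Weinreb amide), acetate displacement and deprotection.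
- The ring B aldehyde comes from 4-bromophenol by double ortho-C-prenylation and bromine–lithium exchange/formylation.
- Ring order: rings A and B are bought as arenes; the seven-membered acetal ring is closed first and contracted to the six-membered ring C last.

Assumption: step 8 is written for the enantiomer of the phosphoric acid that delivers the (2R,3R) product; the first run settles the choice.

**Route**

Step 1
Reactants: 1 4-bromophenol; 2 prenyl bromide (1-bromo-3-methylbut-2-ene)
Product: 4 4-bromo-2,6-bis(3-methylbut-2-en-1-yl)phenol, via 4-bromo-2-prenylphenol 3 (not isolated)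
Conditions: NaH (2.2 equiv), toluene, 0 °C; 2 (2.2 equiv), rt, 24 h
Reagents that add atoms: none
Why: Ortho-selective C-alkylation of a sodium phenoxide in a non-polar solvent (tight ion aggregate, para position blocked by bromine) runs twice, the second time on the phenoxide of 3.

Step 2
Reactants: 4 4-bromo-2,6-bis(3-methylbut-2-en-1-yl)phenol
Product: 6 4-hydroxy-3,5-bis(3-methylbut-2-en-1-yl)benzaldehyde, via dilithiated phenoxide 5 (not isolated)
Conditions: t-BuLi (3.1 equiv), THF, −78 °C; DMF (4 equiv), −78 °C → rt; aq NH4Cl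
Reagents that add atoms: N,N-dimethylformamide (DMF), CN(C)C=O
Why: After O–H deprotonation, bromine–lithium exchange at −78 °C is much faster than deprotonation of the benzylic/allylic CH2 groups, and the aryllithium is formylated by DMF (Bouveault aldehyde synthesis).

Step 3
Reactants: 7 resorcinol
Product: 8 1,3-bis(methoxymethoxy)benzene
Conditions: NaH (2.4 equiv), DMF, 0 °C; MOMCl (2.4 equiv), 0 °C → rt
Reagents that add atoms: chloromethyl methyl ether (MOMCl), COCCl
Why: Williamson etherification installs the MOM groups, which serve as protecting groups and as the ortho-directing groups for steps 4 and 5.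

Step 4
Reactants: 8 1,3-bis(methoxymethoxy)benzene; 2 prenyl bromide
Product: 10 1,3-bis(methoxymethoxy)-2-(3-methylbut-2-en-1-yl)benzene, via 2-lithio arene 9 (not isolated)
Conditions: n-BuLi (1.1 equiv), THF, 0 °C → rt, 1 h; CuI (10 mol %), 2 (1.2 equiv), −78 °C → rt
Reagents that add atoms: none
Why: Directed ortho-metalation occurs at C2 between the two cooperating OMOM groups, and the aryllithium is allylated by prenyl bromide under copper catalysis with SN2 regiochemistry.

Step 5
Reactants: 10 1,3-bis(methoxymethoxy)-2-(3-methylbut-2-en-1-yl)benzene; 11 2-chloro-N-methoxy-N-methylacetamide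
Product: 13 2-chloro-1-[2,4-bis(methoxymethoxy)-3-(3-methylbut-2-en-1-yl)phenyl]ethan-1-one, via 4-lithio arene 12 (not isolated)
Conditions: n-BuLi (1.1 equiv), TMEDA (1.1 equiv), THF, −20 → 0 °C, 1 h; 11 (1.2 equiv), −78 → 0 °C; aq NH4Cl
Reagents that add atoms: none
Why: A second directed ortho-metalation can only occur at C4 (C6 is equivalent), and the Weinreb amide gives the ketone through a chelated tetrahedral adduct that prevents over-addition (Weinreb ketone synthesis).

Step 6
Reactants: 13 2-chloro-1-[2,4-bis(methoxymethoxy)-3-(3-methylbut-2-en-1-yl)phenyl]ethan-1-one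
Product: 15 2-hydroxy-1-[2,4-dihydroxy-3-(3-methylbut-2-en-1-yl)phenyl]ethan-1-one, via acetoxy ketone 14 (not isolated)
Conditions: KOAc (1.5 equiv), DMF, rt, 3 h; then 3 M HCl in MeOH, 40 °C, 3 h
Reagents that add atoms: potassium acetate, CC(=O)[O-].[K+]
Why: SN2 displacement of the activated α-chloride by acetate is followed in the same pot by acid-catalysed methanolysis (transesterification of the acetate, cleavage of both MOM acetals) under conditions mild enough to leave the prenyl group uncyclised.

Step 7
Reactants: 15 2-hydroxy-1-[2,4-dihydroxy-3-(3-methylbut-2-en-1-yl)phenyl]ethan-1-one; 6 4-hydroxy-3,5-bis(3-methylbut-2-en-1-yl)benzaldehyde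
Product: 16 rac-8-hydroxy-2-[4-hydroxy-3,5-bis(3-methylbut-2-en-1-yl)phenyl]-9-(3-methylbut-2-en-1-yl)-4H-1,3-benzodioxepin-5-one
Conditions: PPTS (10 mol %), 4 Å MS, toluene (0.02 M), 45 °C
Reagents that add atoms: none
Why: Acid-catalysed dehydrative acetalisation: the primary hydroxyl forms the hemiacetal, ionisation is assisted by the para-hydroxyl of ring B, and the neighbouring phenolic hydroxyl closes the benzo-fused seven-membered O,O-acetal, while the weak pyridinium acid does not enolise the ketone, so the acetal (a racemate whose stereocentre is erased in step 8) can be isolated.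

Step 8
Reactants: 16 rac-8-hydroxy-2-[4-hydroxy-3,5-bis(3-methylbut-2-en-1-yl)phenyl]-9-(3-methylbut-2-en-1-yl)-4H-1,3-benzodioxepin-5-one
Product: 17 (2R,3R)-3,7-dihydroxy-2-[4-hydroxy-3,5-bis(3-methylbut-2-en-1-yl)phenyl]-8-(3-methylbut-2-en-1-yl)-2,3-dihydro-4H-chromen-4-one (CNP0316331.1)
Conditions: TRIP [3,3′-bis(2,4,6-triisopropylphenyl)-1,1′-binaphthyl-2,2′-diyl hydrogen phosphate] (10 mol %, the one enantiomer that gives 17), 5 Å MS, toluene (0.05 M), 25 °C, 24–48 h
Reagents that add atoms: none
Why: Proposed new method: a chiral phosphoric acid-catalysed enantioselective ring contraction (seven- to six-membered) by 1,2-shift of the acetal carbon from O3 to the adjacent C4, in which the acid ionises the C2–O3 bond to an O1-tethered aryloxy-substituted para-quinone methide/oxocarbenium ion, enolises the liberated α-hydroxy ketone to a Z-enediol held on the phosphate, and the enediol carbon attacks the tethered cation (6-enolendo-exo-trig) so that C2–C3, ring C and both stereocentres form together, C3 (R) being set by enol-face selection inside the chiral hydrogen-bonded ion pair and C2 (R) by chair-like closure with the aryl group equatorial, reinforced by reversible O1–C2 ionisation that funnels to the trans isomer; the closest known reaction types are the Petasis–Ferrier rearrangement, the phosphoric acid-catalysed aza-Petasis–Ferrier rearrangement, the acetal [1,2]-Wittig rearrangement and phosphoric acid-catalysed 1,6-additions to para-quinone methides generated in situ.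

**Compound list**

1 | 4-bromophenol | Oc1ccc(Br)cc1 | starting material
2 | prenyl bromide (1-bromo-3-methylbut-2-ene) | CC(C)=CCBr | starting material
3 | 4-bromo-2-(3-methylbut-2-en-1-yl)phenol | CC(C)=CCc1cc(Br)ccc1O | intermediate
4 | 4-bromo-2,6-bis(3-methylbut-2-en-1-yl)phenol | CC(C)=CCc1cc(Br)cc(CC=C(C)C)c1O | intermediate
5 | lithium 4-lithio-2,6-bis(3-methylbut-2-en-1-yl)phenolate | [Li]c1cc(CC=C(C)C)c(O[Li])c(CC=C(C)C)c1 | intermediate
6 | 4-hydroxy-3,5-bis(3-methylbut-2-en-1-yl)benzaldehyde | CC(C)=CCc1cc(C=O)cc(CC=C(C)C)c1O | intermediate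
7 | resorcinol | Oc1cccc(O)c1 | starting material
8 | 1,3-bis(methoxymethoxy)benzene | COCOc1cccc(OCOC)c1 | intermediate
9 | [2,6-bis(methoxymethoxy)phenyl]lithium | COCOc1cccc(OCOC)c1[Li] | intermediate
10 | 1,3-bis(methoxymethoxy)-2-(3-methylbut-2-en-1-yl)benzene | COCOc1cccc(OCOC)c1CC=C(C)C | intermediate
11 | 2-chloro-N-methoxy-N-methylacetamide | CON(C)C(=O)CCl | starting material
12 | [2,4-bis(methoxymethoxy)-3-(3-methylbut-2-en-1-yl)phenyl]lithium | COCOc1ccc([Li])c(OCOC)c1CC=C(C)C | intermediate
13 | 2-chloro-1-[2,4-bis(methoxymethoxy)-3-(3-methylbut-2-en-1-yl)phenyl]ethan-1-one | COCOc1ccc(C(=O)CCl)c(OCOC)c1CC=C(C)C | intermediate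
14 | 2-[2,4-bis(methoxymethoxy)-3-(3-methylbut-2-en-1-yl)phenyl]-2-oxoethyl acetate | COCOc1ccc(C(=O)COC(C)=O)c(OCOC)c1CC=C(C)C | intermediate
15 | 2-hydroxy-1-[2,4-dihydroxy-3-(3-methylbut-2-en-1-yl)phenyl]ethan-1-one | CC(C)=CCc1c(O)ccc(C(=O)CO)c1O | intermediate
16 | rac-8-hydroxy-2-[4-hydroxy-3,5-bis(3-methylbut-2-en-1-yl)phenyl]-9-(3-methylbut-2-en-1-yl)-4H-1,3-benzodioxepin-5-one | O=C1COC(c2cc(CC=C(C)C)c(O)c(CC=C(C)C)c2)Oc2c1ccc(O)c2CC=C(C)C | intermediate
17 | (2R,3R)-3,7-dihydroxy-2-[4-hydroxy-3,5-bis(3-methylbut-2-en-1-yl)phenyl]-8-(3-methylbut-2-en-1-yl)-2,3-dihydro-4H-chromen-4-one | CC(C)=CCc1cc([C@H]2Oc3c(ccc(O)c3CC=C(C)C)C(=O)[C@@H]2O)cc(CC=C(C)C)c1O | target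

**Step count and risks**

Total steps: 8. Longest linear sequence: 6 steps (7 → 8 → 10 → 13 → 15 → 16 → 17); the ring B branch (1 → 4 → 6) is 2 steps and joins at step 7.

The three steps most likely to fail:

Step 8, the new ring contraction. Enolisation of the released α-hydroxy ketone may be slow, an uncatalysed background reaction may erode the ee, the sense and level of induction are unknown, and long exposure could isomerise the product to the 2-benzyl-2-hydroxybenzofuranone. The fallback uses only known chemistry, sets out from 10 and 6 and comes back at 17. Compound 10 is lithiated to 12 as in step 5 and quenched with N-methoxy-N-methylacetamide to give 1-[2,4-bis(methoxymethoxy)-3-(3-methylbut-2-en-1-yl)phenyl]ethan-1-one F1. Aldehyde 6 is protected (NaH, MOMCl, DMF) as 4-(methoxymethoxy)-3,5-bis(3-methylbut-2-en-1-yl)benzaldehyde F2. Claisen–Schmidt condensation (KOH, EtOH, rt) of the two gives (E)-1-[2,4-bis(methoxymethoxy)-3-(3-methylbut-2-en-1-yl)phenyl]-3-[4-(methoxymethoxy)-3,5-bis(3-methylbut-2-en-1-yl)phenyl]prop-2-en-1-one F3. Juliá–Colonna epoxidation (poly-L-leucine, urea–H2O2, DBU, THF), a nucleophilic epoxidation that leaves the isolated prenyl alkenes untouched, gives (2R,3S)-2,3-epoxy-1-[2,4-bis(methoxymethoxy)-3-(3-methylbut-2-en-1-yl)phenyl]-3-[4-(methoxymethoxy)-3,5-bis(3-methylbut-2-en-1-yl)phenyl]propan-1-one F4. HCl in MeOH (45 °C) then removes the three MOM groups, and the freed ortho-hydroxyl opens the epoxide at the benzylic carbon with inversion (6-endo) to give 17.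

Step 7, the seven-membered acetal. A para-hydroxybenzaldehyde is a poor acetalisation partner, and the product ionises easily on silica, so it may not be isolable. The fallback sets out from 6 and 15 and comes back at 16. The ring B phenol is masked first (TBSCl, imidazole, DMF) to give 4-[(tert-butyldimethylsilyl)oxy]-3,5-bis(3-methylbut-2-en-1-yl)benzaldehyde F5. Acetalisation with 15 under standard conditions (PPTS, benzene, Dean–Stark) gives 2-{4-[(tert-butyldimethylsilyl)oxy]-3,5-bis(3-methylbut-2-en-1-yl)phenyl}-8-hydroxy-9-(3-methylbut-2-en-1-yl)-4H-1,3-benzodioxepin-5-one F6, which cannot ionise through a quinone methide and survives chromatography. Buffered desilylation (TBAF, AcOH, THF, 0 °C) releases 16, which is used at once in step 8.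

Step 5, the second ortho-lithiation. The ArCH2 of the prenyl group is benzylic and allylic and is flanked by both OMOM groups, so lateral lithiation may compete with ring lithiation. The fallback sets out from 10 and comes back at 12 (and so at 13). Electrophilic bromination of the electron-rich ring (NBS, MeCN, −20 °C) gives 1-bromo-2,4-bis(methoxymethoxy)-3-(3-methylbut-2-en-1-yl)benzene F7. Bromine–lithium exchange (n-BuLi, THF, −78 °C, 10 min), which is far faster than any deprotonation, gives 12 regiospecifically, and this is quenched with 11 as before.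

**Further compounds**

F1 | step 8 | 1-[2,4-bis(methoxymethoxy)-3-(3-methylbut-2-en-1-yl)phenyl]ethan-1-one | COCOc1ccc(C(C)=O)c(OCOC)c1CC=C(C)C
F2 | step 8 | 4-(methoxymethoxy)-3,5-bis(3-methylbut-2-en-1-yl)benzaldehyde | COCOc1c(CC=C(C)C)cc(C=O)cc1CC=C(C)C
F3 | step 8 | (E)-1-[2,4-bis(methoxymethoxy)-3-(3-methylbut-2-en-1-yl)phenyl]-3-[4-(methoxymethoxy)-3,5-bis(3-methylbut-2-en-1-yl)phenyl]prop-2-en-1-one | COCOc1ccc(C(=O)/C=C/c2cc(CC=C(C)C)c(OCOC)c(CC=C(C)C)c2)c(OCOC)c1CC=C(C)C
F4 | step 8 | (2R,3S)-2,3-epoxy-1-[2,4-bis(methoxymethoxy)-3-(3-methylbut-2-en-1-yl)phenyl]-3-[4-(methoxymethoxy)-3,5-bis(3-methylbut-2-en-1-yl)phenyl]propan-1-one | COCOc1ccc(C(=O)[C@@H]2O[C@H]2c3cc(CC=C(C)C)c(OCOC)c(CC=C(C)C)c3)c(OCOC)c1CC=C(C)C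
F5 | step 7 | 4-[(tert-butyldimethylsilyl)oxy]-3,5-bis(3-methylbut-2-en-1-yl)benzaldehyde | CC(C)=CCc1cc(C=O)cc(CC=C(C)C)c1O[Si](C)(C)C(C)(C)C
F6 | step 7 | 2-{4-[(tert-butyldimethylsilyl)oxy]-3,5-bis(3-methylbut-2-en-1-yl)phenyl}-8-hydroxy-9-(3-methylbut-2-en-1-yl)-4H-1,3-benzodioxepin-5-one | O=C1COC(c2cc(CC=C(C)C)c(O[Si](C)(C)C(C)(C)C)c(CC=C(C)C)c2)Oc2c1ccc(O)c2CC=C(C)C
F7 | step 5 | 1-bromo-2,4-bis(methoxymethoxy)-3-(3-methylbut-2-en-1-yl)benzene | COCOc1ccc(Br)c(OCOC)c1CC=C(C)C
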